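**Strategy.** The γ-lactone is disconnected at the bond between the quaternary carbon C2 and the ring methylene C3. The route exploits the fact that lactone oxygen O1 holds C2 and the carbonyl carbon C5 in a 1,3-relationship: C5, at the aldehyde level, becomes the acetal carbon of a 1,3-dioxolan-4-one built on the C2 α-hydroxy acid and carries C4–C3 as a 2-bromoethyl arm. Intramolecular C-alkylation of the dioxolanone enolate closes ring O1–C2–C3–C4–C5, sets the quaternary stereocentre from the acetal centre and gives a 2,7-dioxabicyclo[2.2.1]heptan-3-one, which oxidation turns into the lactone. The hydroxy diacid comes from an Evans glyoxylate aldol; D-malate is attached last.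

Key step: step 6

Remark: locants follow the lactone ring (O1, C2 quaternary, C3, C4, C5 carbonyl); Cα is the side-chain CH; ethyl glyoxylate is assumed to be used as the freshly distilled monomer.

Step 1
Reactants: 1 12-bromododecanoic acid
Product: 2 12-(benzyloxy)dodecanoic acid
Conditions: BnOH, NaH, Bu4NI (cat.), THF, 0 °C → reflux; aq. HCl
Reagents that add atoms: benzyl alcohol, OCc1ccccc1
Why: Williamson ether synthesis, in which the carboxylate formed first is inert and excess sodium benzyloxide displaces the unhindered primary bromide by SN2.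

Step 2
Reactants: 2 12-(benzyloxy)dodecanoic acid; 3 (4R)-4-benzyl-1,3-oxazolidin-2-one
Product: 5 (4R)-4-benzyl-3-[12-(benzyloxy)dodecanoyl]-1,3-oxazolidin-2-one, via mixed pivalic anhydride 4 (not isolated)
Conditions: PivCl, Et3N, THF, −20 °C; then 3, LiCl, −20 °C → rt
Reagents that add atoms: none
Why: N-acylation of the oxazolidinone through a mixed pivalic anhydride, whose hindered pivaloyl carbonyl directs the LiCl-activated auxiliary to the dodecanoyl carbonyl.

Step 3
Reactants: 5 (4R)-4-benzyl-3-[12-(benzyloxy)dodecanoyl]-1,3-oxazolidin-2-one; 6 ethyl glyoxylate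
Product: 8 ethyl (2R,3R)-3-{[(4R)-4-benzyl-2-oxo-1,3-oxazolidin-3-yl]carbonyl}-13-(benzyloxy)-2-hydroxytridecanoate, via boron Z-enolate 7 (not isolated)
Conditions: Bu2BOTf, iPr2NEt, CH2Cl2, −78 → 0 °C; 6, −78 → 0 °C; H2O2, MeOH, pH 7 phosphate buffer, 0 °C
Reagents that add atoms: none
Why: Evans syn aldol, in which the boron Z-enolate reacts through a Zimmerman–Traxler chair on the face opposite the (4R)-benzyl group and so sets Cα as R and the carbinol carbon as R (syn) in one operation.

Step 4
Reactants: 8 ethyl (2R,3R)-3-{[(4R)-4-benzyl-2-oxo-1,3-oxazolidin-3-yl]carbonyl}-13-(benzyloxy)-2-hydroxytridecanoate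
Product: 10 (2R,3R)-2-[10-(benzyloxy)decyl]-3-hydroxybutanedioic acid, via peroxy acid 9 (not isolated)
Conditions: LiOH, H2O2, THF/H2O, 0 °C → rt; Na2SO3; HCl to pH 2
Reagents that add atoms: hydrogen peroxide, OO; lithium hydroxide, [Li+].[OH-]
Why: Hydroperoxide cleaves the exocyclic imide carbonyl selectively while hydroxide saponifies the activated α-hydroxy ester, both without epimerising Cα, and the auxiliary is recovered.

Step 5
Reactants: 10 (2R,3R)-2-[10-(benzyloxy)decyl]-3-hydroxybutanedioic acid; 11 3-bromo-1,1-dimethoxypropane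
Product: 13 (2R)-12-(benzyloxy)-2-[(2R,4R)-2-(2-bromoethyl)-5-oxo-1,3-dioxolan-4-yl]dodecanoic acid, via tris(trimethylsilyl) derivative 12 (not isolated)
Conditions: (Me3Si)2NH, Me3SiCl (cat.), CH2Cl2, reflux, then evaporation; 11, Me3SiOTf (cat.), CH2Cl2, −78 → −30 °C; pyridine, then aqueous work-up at pH 4
Reagents that add atoms: none
Why: Silyl-transfer acetalisation (Me3SiOTf-catalysed exchange of the dimethyl acetal with the silyl ether and the α-silyl ester) should close the five-membered dioxolanone in preference to the six-membered ring through the distal carboxyl, and the carbinol stereocentre is expected to set the new acetal centre cis (2R) under kinetic control, the minor trans isomer being removed by chromatography.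

Step 6
Reactants: 13 (2R)-12-(benzyloxy)-2-[(2R,4R)-2-(2-bromoethyl)-5-oxo-1,3-dioxolan-4-yl]dodecanoic acid
Product: 15 (2R)-12-(benzyloxy)-2-[(1R,4S)-3-oxo-2,7-dioxabicyclo[2.2.1]heptan-4-yl]dodecanoic acid, via dilithio carboxylate enolate 14 (not isolated)
Conditions: LiN(SiMe3)2 (2.1 equiv), THF/DMPU, −78 → −20 °C, high dilution; AcOH, −78 °C
Reagents that add atoms: none
Why: The first equivalent of base forms the carboxylate, the second removes the ring C–H at C2 (the Cα–H next to a carboxylate is far less acidic, so no β-elimination path opens), and the enolate carbon of the dilithio species then displaces bromide from the 2-bromoethyl arm by intramolecular SN2 C-alkylation. The closest known reaction type is the alkylation of lithium enolates of 2,5-disubstituted 1,3-dioxolan-4-ones (self-regeneration of stereocentres, also as the carboxylate dianion of the malic-acid-derived acetal), combined with the intramolecular enolate alkylations that close bicyclo[2.2.1]heptanones. Ring O1–C2–C3–C4–C5 closes in the 5-(enolexo)-exo-tet mode and turns the monocyclic acetal into the 2,7-dioxabicyclo[2.2.1]heptan-3-one. The new quaternary centre C2 is controlled only by the acetal carbon C5: the arm is fixed on one face of the planar enolate and can reach C2 from that face alone, so the cis-(2R,4R) acetal must give (S)-C2, while Cα, not being deprotonated, keeps its R configuration. The step needs C- over O-alkylation and substitution over loss of HBr: O-alkylation would demand a bridgehead ketene acetal, E2 is held back because the amide base is consumed at −78 °C before warming and the lithium enolate in THF/DMPU is a better nucleophile than base, and dilution suppresses intermolecular alkylation.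

Step 7
Reactants: 15 (2R)-12-(benzyloxy)-2-[(1R,4S)-3-oxo-2,7-dioxabicyclo[2.2.1]heptan-4-yl]dodecanoic acid
Product: 17 (2S)-2-[(1R)-11-(benzyloxy)-1-carboxyundecyl]-5-oxooxolane-2-carboxylic acid, via lactol diacid 16 (not isolated)
Conditions: CrO3, H2SO4, H2O, acetone, 0 °C
Reagents that add atoms: water, O
Why: Aqueous acid opens the strained bicyclic acylal to the lactol and Jones oxidation takes the lactol to the γ-lactone, leaving the benzyl ether, both acids and both stereocentres untouched.

Step 8
Reactants: 17 (2S)-2-[(1R)-11-(benzyloxy)-1-carboxyundecyl]-5-oxooxolane-2-carboxylic acid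
Product: 18 (2S)-2-[(1R)-1-carboxy-11-hydroxyundecyl]-5-oxooxolane-2-carboxylic acid
Conditions: H2 (1 atm), Pd/C, EtOAc, rt
Reagents that add atoms: none
Why: Hydrogenolysis of the benzyl ether over Pd/C frees the primary alcohol, the lactone and the carboxylic acids being inert.

Step 9
Reactants: 18 (2S)-2-[(1R)-1-carboxy-11-hydroxyundecyl]-5-oxooxolane-2-carboxylic acid; 19 (R)-malic acid (D-malic acid)
Product: 22 (2S)-2-[(1R)-1-carboxy-11-{[(2R)-3-carboxy-2-hydroxypropanoyl]oxy}undecyl]-5-oxooxolane-2-carboxylic acid, via O-trifluoroacetyl-D-malic anhydride 20 (not isolated), via O-trifluoroacetyl ester 21 (not isolated)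
Conditions: 19 (3 equiv), (CF3CO)2O, 0 °C → rt, then evaporation; 18, THF, 0 °C → rt; H2O/THF, rt
Reagents that add atoms: none
Why: Regioselective alcoholysis of a cyclic anhydride, in which the primary alcohol opens the trifluoroacetylated malic anhydride at the carbonyl next to the electron-poor OCOCF3-bearing carbon to give the 1-ester with the 4-carboxyl free, the labile trifluoroacetate is hydrolysed on aqueous treatment, and the (R) centre of the malate is not touched.

**Compound list**

1 | 12-bromododecanoic acid | OC(=O)CCCCCCCCCCCBr | starting material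
2 | 12-(benzyloxy)dodecanoic acid | OC(=O)CCCCCCCCCCCOCc1ccccc1 | intermediate
3 | (4R)-4-benzyl-1,3-oxazolidin-2-one | O=C1N[C@H](Cc2ccccc2)CO1 | starting material
4 | 12-(benzyloxy)dodecanoic pivalic anhydride | CC(C)(C)C(=O)OC(=O)CCCCCCCCCCCOCc1ccccc1 | intermediate
5 | (4R)-4-benzyl-3-[12-(benzyloxy)dodecanoyl]-1,3-oxazolidin-2-one | O=C(CCCCCCCCCCCOCc1ccccc1)N1[C@H](Cc2ccccc2)COC1=O | intermediate
6 | ethyl glyoxylate | CCOC(=O)C=O | starting material
7 | dibutylboron Z-enolate of 5 | CCCCB(CCCC)O/C(=C\CCCCCCCCCCOCc1ccccc1)N1[C@H](Cc2ccccc2)COC1=O | intermediate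
8 | ethyl (2R,3R)-3-{[(4R)-4-benzyl-2-oxo-1,3-oxazolidin-3-yl]carbonyl}-13-(benzyloxy)-2-hydroxytridecanoate | CCOC(=O)[C@H](O)[C@@H](CCCCCCCCCCOCc1ccccc1)C(=O)N1[C@H](Cc2ccccc2)COC1=O | intermediate
9 | monoperoxy acid of 10 (peroxy acid at the Cα carboxyl) | OC(=O)[C@H](O)[C@@H](CCCCCCCCCCOCc1ccccc1)C(=O)OO | intermediate
10 | (2R,3R)-2-[10-(benzyloxy)decyl]-3-hydroxybutanedioic acid | OC(=O)[C@H](O)[C@@H](CCCCCCCCCCOCc1ccccc1)C(=O)O | intermediate
11 | 3-bromo-1,1-dimethoxypropane | COC(OC)CCBr | starting material
12 | tris(trimethylsilyl) derivative of 10 (silyl ether and two silyl esters) | C[Si](C)(C)OC(=O)[C@H](O[Si](C)(C)C)[C@@H](CCCCCCCCCCOCc1ccccc1)C(=O)O[Si](C)(C)C | intermediate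
13 | (2R)-12-(benzyloxy)-2-[(2R,4R)-2-(2-bromoethyl)-5-oxo-1,3-dioxolan-4-yl]dodecanoic acid (arm and side chain cis) | O=C1O[C@H](CCBr)O[C@@H]1[C@@H](CCCCCCCCCCOCc2ccccc2)C(=O)O | intermediate
14 | dilithium carboxylate enolate of 13 | [Li+].[Li+].[O-]C(=O)[C@H](CCCCCCCCCCOCc1ccccc1)C1=C([O-])O[C@H](CCBr)O1 | intermediate
15 | (2R)-12-(benzyloxy)-2-[(1R,4S)-3-oxo-2,7-dioxabicyclo[2.2.1]heptan-4-yl]dodecanoic acid | O=C1O[C@@H]2CC[C@]1(O2)[C@@H](CCCCCCCCCCOCc3ccccc3)C(=O)O | intermediate
16 | (2S)-2-[(1R)-11-(benzyloxy)-1-carboxyundecyl]-5-hydroxyoxolane-2-carboxylic acid (lactol, both anomers) | c1ccccc1COCCCCCCCCCC[C@@H](C(=O)O)[C@]2(C(=O)O)CCC(O)O2 | intermediate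
17 | (2S)-2-[(1R)-11-(benzyloxy)-1-carboxyundecyl]-5-oxooxolane-2-carboxylic acid | c1ccccc1COCCCCCCCCCC[C@@H](C(=O)O)[C@]2(C(=O)O)CCC(=O)O2 | intermediate
18 | (2S)-2-[(1R)-1-carboxy-11-hydroxyundecyl]-5-oxooxolane-2-carboxylic acid | OCCCCCCCCCC[C@@H](C(=O)O)[C@]1(C(=O)O)CCC(=O)O1 | intermediate
19 | (R)-malic acid (D-malic acid) | OC(=O)C[C@@H](O)C(=O)O | starting material
20 | (3R)-2,5-dioxooxolan-3-yl trifluoroacetate (O-trifluoroacetyl-D-malic anhydride) | O=C1C[C@@H](OC(=O)C(F)(F)F)C(=O)O1 | intermediate
21 | O-trifluoroacetyl derivative of 22 (at the malate hydroxyl) | OC(=O)C[C@@H](OC(=O)C(F)(F)F)C(=O)OCCCCCCCCCC[C@@H](C(=O)O)[C@]1(C(=O)O)CCC(=O)O1 | intermediate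
22 | (2S)-2-[(1R)-1-carboxy-11-{[(2R)-3-carboxy-2-hydroxypropanoyl]oxy}undecyl]-5-oxooxolane-2-carboxylic acid | O=C(O)C[C@@H](O)C(=O)OCCCCCCCCCC[C@@H](C(=O)O)[C@]1(C(=O)O)CCC(=O)O1 | target

**Count.** Total steps: 9. Longest linear sequence: 9 steps (1 → 22); D-malic acid 19 enters in the last step.

**Steps most likely to fail**

1. Step 6 (key ring closure). Loss of HBr from the arm (E2) or thermal breakdown of the dilithio enolate may outrun the strained 5-exo-tet closure.
 Fallback, setting out from 8 and returning at 17: the quaternary centre is built by intermolecular alkylation of a tert-butyl dioxolanone. That alkylation adds trans to the acetal substituent and therefore needs the epimeric carbinol.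
 - Mitsunobu inversion of 8 (4-nitrobenzoic acid, PPh3, DIAD, THF) should give the inverted 4-nitrobenzoate F1.
 - LiOH/H2O2 then removes nitrobenzoate, ethyl ester and auxiliary to give the anti hydroxy diacid F2.
 - Pivalaldehyde with TsOH (pentane, azeotropic removal of water) should give the cis tert-butyl dioxolanone acid F3.
 - LiN(SiMe3)2 (2.1 equiv) and allyl bromide at −78 °C should give the allylated dioxolanone F4, the electrophile entering opposite the tert-butyl group.
 - 9-BBN followed by NaOH/H2O2 hydroborates the alkene and saponifies the acetal to the dihydroxy diacid F5.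
 - Jones oxidation of F5 takes the primary alcohol to the acid, which lactonises onto the tertiary hydroxyl to give 17.

2. Step 5 (acetal formation). The oxocarbenium intermediate may close onto the distal Cα carboxyl (six-membered ring), and cis selectivity at the acetal centre may be incomplete; the latter would later surface as epimerisation at C2.
 Fallback, setting out from 10 and returning at 13: kinetic silyl-transfer closure is replaced by equilibrium control. The free acid 10 and 11 are equilibrated with BF3·OEt2 in Et2O at rt, so that ring size and cis geometry are set by stability, as for malic acid with pivalaldehyde. The minor isomers are recycled by re-equilibration. No new compound is made.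

3. Step 9 (malate attachment). Anhydride exchange with the two free carboxylic acids of 18 may cause self-acylation and oligomers, and some attack may occur at the distal anhydride carbonyl.
 Fallback, setting out from 18 and returning at 22: the core acids are masked first.
 - BnBr and Cs2CO3 in DMF alkylate only the carboxylates and should give the dibenzyl ester F6.
 - Acylation of F6 with 20 as in step 9, followed by aqueous cleavage of the trifluoroacetate, should give the dibenzyl ester mono-acid F7.
 - H2 over Pd/C then gives 22.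

**Further compounds**

F1 | step 6 | ethyl (2S,3R)-3-{[(4R)-4-benzyl-2-oxo-1,3-oxazolidin-3-yl]carbonyl}-13-(benzyloxy)-2-[(4-nitrobenzoyl)oxy]tridecanoate | CCOC(=O)[C@@H](OC(=O)c1ccc(cc1)[N+](=O)[O-])[C@@H](CCCCCCCCCCOCc2ccccc2)C(=O)N3[C@H](Cc4ccccc4)COC3=O
F2 | step 6 | (2R,3S)-2-[10-(benzyloxy)decyl]-3-hydroxybutanedioic acid | OC(=O)[C@@H](O)[C@@H](CCCCCCCCCCOCc1ccccc1)C(=O)O
F3 | step 6 | (2R)-12-(benzyloxy)-2-[(2S,4S)-2-tert-butyl-5-oxo-1,3-dioxolan-4-yl]dodecanoic acid | O=C1O[C@@H](C(C)(C)C)O[C@H]1[C@@H](CCCCCCCCCCOCc2ccccc2)C(=O)O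
F4 | step 6 | (2R)-12-(benzyloxy)-2-[(2S,4S)-2-tert-butyl-5-oxo-4-(prop-2-en-1-yl)-1,3-dioxolan-4-yl]dodecanoic acid | O=C1O[C@@H](C(C)(C)C)O[C@@]1(CC=C)[C@@H](CCCCCCCCCCOCc2ccccc2)C(=O)O
F5 | step 6 | (2S,3R)-3-[10-(benzyloxy)decyl]-2-hydroxy-2-(3-hydroxypropyl)butanedioic acid | OCCC[C@@](O)(C(=O)O)[C@@H](CCCCCCCCCCOCc1ccccc1)C(=O)O
F0 | step 5 | none | none
F6 | step 9 | benzyl (2S)-2-[(2R)-1-(benzyloxy)-12-hydroxy-1-oxododecan-2-yl]-5-oxooxolane-2-carboxylate | OCCCCCCCCCC[C@@H](C(=O)OCc2ccccc2)[C@]1(C(=O)OCc3ccccc3)CCC(=O)O1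
F7 | step 9 | dibenzyl ester of 22 at the two core carboxyls (malate 4-carboxyl free) | OC(=O)C[C@@H](O)C(=O)OCCCCCCCCCC[C@@H](C(=O)OCc2ccccc2)[C@]1(C(=O)OCc3ccccc3)CCC(=O)O1
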